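**Plan**
- The oxolane is numbered O1, C2–C5 so that the C2 aryl group is trans to the C3 hydroxymethyl and the C5 aryl group cis to the C4 hydroxymethyl; the target is the 2S,3R,4R,5R isomer with the two aryl groups cis.
- Feature used: C2 is a benzylic CH bonded to O1, and C3 bears a one-carbon substituent that can be an ester, so a carbenoid at C3 can insert into the C2–H bond across the chain C3–C4–C5–O1–C2.
- Retrosynthesis: first the O–Si bonds and the oxidation level at C3, then the ring bond C2–C3 (carbenoid C–H insertion), then O1–C2 (reductive etherification with silylated syringaldehyde), then C4–C5 (aldol of a succinate imide with the same aldehyde).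
- Forward: the aldol joins C4–C5, etherification joins O1–C2, the auxiliary carbonyl becomes the C4 silyloxymethyl, a diazo group is placed on C3, and the only ring closes by C2–C3 bond formation; reduction and desilylation finish.
- Stereochemistry: C4 and C5 come from the oxazolidinone-controlled anti aldol, C2 from the substrate-controlled insertion, C3 from base equilibration of the ester to the position trans to both neighbours.

Key step: step 8

Assumption: the MgCl2-catalysed anti aldol of an N-acyl oxazolidinone is taken to add the aldehyde to the face of the chelated Z-enolate away from the benzyl group (the sense of enolate alkylation), so the (R)-auxiliary is the one that leads to the 3S,4R adduct 7.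

Notation: Ar = 3,5-dimethoxy-4-(triisopropylsilyloxy)phenyl. The phenols carry triisopropylsilyl groups and the ester is tert-butyl, so that the alkoxide equilibration spares the aryl silyl ethers and the hydroxy ester 9 does not lactonise.

**Step 1**
Reactants: 1 syringaldehyde (4-hydroxy-3,5-dimethoxybenzaldehyde)
Product: 2 3,5-dimethoxy-4-(triisopropylsilyloxy)benzaldehyde
Conditions: TIPSCl, imidazole, DMAP (cat.), DMF, rt
Reagents that add atoms: chlorotriisopropylsilane, CC(C)[Si](Cl)(C(C)C)C(C)C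
Why: Imidazole-promoted O-silylation of the phenol (silyl ether formation) masks the acidic OH with a hindered group that should survive the later base and hydride steps and leaves the aldehyde free.

**Step 2**
Reactants: 3 mono-tert-butyl succinate (4-tert-butoxy-4-oxobutanoic acid); 4 (4R)-4-benzyl-1,3-oxazolidin-2-one
Product: 6 tert-butyl 4-[(4R)-4-benzyl-2-oxo-1,3-oxazolidin-3-yl]-4-oxobutanoate, via mixed pivalic anhydride 5 (not isolated)
Conditions: PivCl, Et3N, THF, −20 °C; then 4, LiCl, −20 °C → rt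
Reagents that add atoms: none
Why: N-Acylation of the oxazolidinone through a mixed pivalic anhydride (LiCl/Et3N method), in which the nitrogen attacks the unhindered succinyl carbonyl of 5 and the tert-butyl ester does not react.

**Step 3**
Reactants: 6 tert-butyl 4-[(4R)-4-benzyl-2-oxo-1,3-oxazolidin-3-yl]-4-oxobutanoate; 2 3,5-dimethoxy-4-(triisopropylsilyloxy)benzaldehyde
Product: 7 tert-butyl (3S,4R)-3-[(4R)-4-benzyl-2-oxo-1,3-oxazolidine-3-carbonyl]-4-Ar-4-(trimethylsilyloxy)butanoate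
Conditions: MgCl2 (0.2 equiv), Et3N, Me3SiCl, EtOAc, rt; filtration through silica
Reagents that add atoms: chlorotrimethylsilane, C[Si](C)(C)Cl
Why: Evans magnesium-halide-catalysed anti aldol, in which Et3N enolises the MgCl2-chelated imide to the Z-enolate, the aldehyde adds to the face away from the benzyl group through a boat-like transition state that gives the anti diad, and Me3SiCl silylates the aldolate so that the addition cannot revert; the auxiliary thereby sets C3 and C4 of the butanoate, the later ring C4 and C5.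

**Step 4**
Reactants: 7 tert-butyl (3S,4R)-3-[(4R)-4-benzyl-2-oxo-1,3-oxazolidine-3-carbonyl]-4-Ar-4-(trimethylsilyloxy)butanoate; 2 3,5-dimethoxy-4-(triisopropylsilyloxy)benzaldehyde
Product: 8 tert-butyl (3S,4R)-3-[(4R)-4-benzyl-2-oxo-1,3-oxazolidine-3-carbonyl]-4-Ar-4-(Ar-methoxy)butanoate
Conditions: Et3SiH, Me3SiOTf (cat.), CH2Cl2, −78 °C
Reagents that add atoms: none
Why: Reductive etherification, in which Me3SiOTf joins the silyl ether and the aldehyde to an oxocarbenium ion that Et3SiH reduces to the benzylic ether; the carbinol C–O bond is not broken, so C4 keeps its configuration, and the meta-methoxy groups and the neighbouring acyl group disfavour ionisation at that carbon.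

**Step 5**
Reactants: 8 tert-butyl (3S,4R)-3-[(4R)-4-benzyl-2-oxo-1,3-oxazolidine-3-carbonyl]-4-Ar-4-(Ar-methoxy)butanoate
Product: 9 tert-butyl (3R,4R)-4-Ar-4-(Ar-methoxy)-3-(hydroxymethyl)butanoate
Conditions: LiBH4, MeOH (1 equiv), THF, 0 °C
Reagents that add atoms: none
Why: Reductive cleavage of the N-acyl oxazolidinone, in which hydride attacks the activated exocyclic imide carbonyl and takes it to the primary alcohol, while the hindered tert-butyl ester should be neither reduced nor attacked by the new alkoxide at 0 °C and the auxiliary is recovered.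

**Step 6**
Reactants: 9 tert-butyl (3R,4R)-4-Ar-4-(Ar-methoxy)-3-(hydroxymethyl)butanoate
Product: 10 tert-butyl (3R,4R)-3-{[tert-butyl(dimethyl)silyl]oxymethyl}-4-Ar-4-(Ar-methoxy)butanoate
Conditions: TBSCl, imidazole, DMF, rt
Reagents that add atoms: tert-butylchlorodimethylsilane, CC(C)(C)[Si](C)(C)Cl
Why: Silylation of the primary alcohol (silyl ether formation) gives an oxygen substituent whose adjacent C–H bonds cannot be reached by a five-membered insertion.

**Step 7**
Reactants: 10 tert-butyl (3R,4R)-3-{[tert-butyl(dimethyl)silyl]oxymethyl}-4-Ar-4-(Ar-methoxy)butanoate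
Product: 12 tert-butyl (3R,4R)-2-diazo-3-{[tert-butyl(dimethyl)silyl]oxymethyl}-4-Ar-4-(Ar-methoxy)butanoate, via trifluoroacetyl ester 11 (not isolated)
Conditions: LiN(SiMe3)2, THF, −78 °C; CF3CO2CH2CF3; aq. NH4Cl; then MsN3, Et3N, H2O, MeCN, rt
Reagents that add atoms: methanesulfonyl azide, CS(=O)(=O)N=[N+]=[N-]
Why: Detrifluoroacetylative Regitz diazo transfer, in which the lithium ester enolate is C-acylated by the trifluoroethyl ester and the resulting 1,3-dicarbonyl compound 11 takes up N2 from MsN3 with loss of the trifluoroacetyl group as the sulfonamide; the two stereocentres are not α to a carbonyl group and are untouched.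

**Step 8**
Reactants: 12 tert-butyl (3R,4R)-2-diazo-3-{[tert-butyl(dimethyl)silyl]oxymethyl}-4-Ar-4-(Ar-methoxy)butanoate
Product: 14 tert-butyl (2S,3S,4R,5R)-4-{[tert-butyl(dimethyl)silyl]oxymethyl}-2,5-di-Ar-oxolane-3-carboxylate, via C3-epimeric insertion ester 13 (not isolated)
Conditions: Rh2(O2CCPh3)4 (1 mol %), CH2Cl2, −78 → 0 °C, slow addition of 12; evaporation; then KOtBu (0.3 equiv), t-BuOH/THF, rt
Reagents that add atoms: none
Why: Rh2(O2CCPh3)4 expels N2 from 12 to give an electrophilic rhodium carbenoid at C3, which takes up the hydridic C2–H bond (benzylic and next to O1) in a concerted three-centre insertion; this is the known dirhodium-catalysed intramolecular 1,5 C–H insertion of α-diazo esters next to ether oxygen. The oxolane closes by C2–C3 bond formation through a five-membered transition state that holds O1 in the ring (1,5-insertion). C2 is set by the substrate: the rhodium with its carboxylate wall should sit on the ring face away from the C4 silyloxymethyl group, and the C2 aryl group turns away from that wall into a pseudo-equatorial position cis to the C5 aryl group, the C–H bond reacting with retention. C3 forms first under kinetic control, probably with the ester cis to the C2 aryl group (13), and KOtBu then equilibrates it through the ester enolate to the isomer trans to both the C2 aryl and the C4 silyloxymethyl group, the least crowded arrangement. The step needs insertion to win over the 1,2-hydride shift from C4 and over attack on the electron-rich C5 arene; the bulky triphenylacetate ligands and the low temperature hold back the hydride shift, and the double activation of the C2–H bond, the only activated C–H bond that a five-membered closure can reach, directs the carbenoid there.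

**Step 9**
Reactants: 14 tert-butyl (2S,3S,4R,5R)-4-{[tert-butyl(dimethyl)silyl]oxymethyl}-2,5-di-Ar-oxolane-3-carboxylate
Product: 15 [(2S,3R,4R,5R)-4-{[tert-butyl(dimethyl)silyl]oxymethyl}-2,5-di-Ar-oxolan-3-yl]methanol
Conditions: LiAlH4, THF, 0 °C
Reagents that add atoms: none
Why: LiAlH4 reduction of the ester to the primary alcohol, in which hydride addition is faster than enolisation so that the equilibrated C3 centre is kept, and the silyl ethers should withstand the reagent at 0 °C.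

**Step 10**
Reactants: 15 [(2S,3R,4R,5R)-4-{[tert-butyl(dimethyl)silyl]oxymethyl}-2,5-di-Ar-oxolan-3-yl]methanol
Product: 16 [(2S,3R,4R,5R)-2,5-bis(4-hydroxy-3,5-dimethoxyphenyl)oxolane-3,4-diyl]dimethanol
Conditions: Bu4NF, AcOH, THF, 0 °C → rt
Reagents that add atoms: none
Why: Fluoride-induced desilylation removes the two aryl silyl ethers and the alkyl silyl ether in one operation, and the acetic acid buffer keeps the freed phenols protonated so that the benzylic ether carbons C2 and C5 are not opened through quinone methides.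

**Compound list**
1 | syringaldehyde | COc1cc(C=O)cc(OC)c1O | starting material
2 | 3,5-dimethoxy-4-(triisopropylsilyloxy)benzaldehyde | COc1cc(C=O)cc(OC)c1O[Si](C(C)C)(C(C)C)C(C)C | intermediate
3 | mono-tert-butyl succinate | CC(C)(C)OC(=O)CCC(=O)O | starting material
4 | (4R)-4-benzyl-1,3-oxazolidin-2-one | O=C1N[C@H](Cc2ccccc2)CO1 | starting material
5 | 4-tert-butoxy-4-oxobutanoic pivalic anhydride | CC(C)(C)OC(=O)CCC(=O)OC(=O)C(C)(C)C | intermediate
6 | tert-butyl 4-[(4R)-4-benzyl-2-oxo-1,3-oxazolidin-3-yl]-4-oxobutanoate | CC(C)(C)OC(=O)CCC(=O)N1[C@H](Cc2ccccc2)COC1=O | intermediate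
7 | tert-butyl (3S,4R)-3-[(4R)-4-benzyl-2-oxo-1,3-oxazolidine-3-carbonyl]-4-Ar-4-(trimethylsilyloxy)butanoate | C[Si](C)(C)O[C@@H](c1cc(OC)c(O[Si](C(C)C)(C(C)C)C(C)C)c(OC)c1)[C@@H](C(=O)N1[C@H](Cc2ccccc2)COC1=O)CC(=O)OC(C)(C)C | intermediate
8 | tert-butyl (3S,4R)-3-[(4R)-4-benzyl-2-oxo-1,3-oxazolidine-3-carbonyl]-4-Ar-4-(Ar-methoxy)butanoate | COc1cc(cc(OC)c1O[Si](C(C)C)(C(C)C)C(C)C)CO[C@@H](c1cc(OC)c(O[Si](C(C)C)(C(C)C)C(C)C)c(OC)c1)[C@@H](C(=O)N1[C@H](Cc2ccccc2)COC1=O)CC(=O)OC(C)(C)C | intermediate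
9 | tert-butyl (3R,4R)-4-Ar-4-(Ar-methoxy)-3-(hydroxymethyl)butanoate | COc1cc(cc(OC)c1O[Si](C(C)C)(C(C)C)C(C)C)CO[C@@H](c1cc(OC)c(O[Si](C(C)C)(C(C)C)C(C)C)c(OC)c1)[C@@H](CO)CC(=O)OC(C)(C)C | intermediate
10 | tert-butyl (3R,4R)-3-{[tert-butyl(dimethyl)silyl]oxymethyl}-4-Ar-4-(Ar-methoxy)butanoate | COc1cc(cc(OC)c1O[Si](C(C)C)(C(C)C)C(C)C)CO[C@@H](c1cc(OC)c(O[Si](C(C)C)(C(C)C)C(C)C)c(OC)c1)[C@@H](CO[Si](C)(C)C(C)(C)C)CC(=O)OC(C)(C)C | intermediate
11 | tert-butyl (3R,4R)-3-{[tert-butyl(dimethyl)silyl]oxymethyl}-4-Ar-4-(Ar-methoxy)-2-(trifluoroacetyl)butanoate, C2 epimers | COc1cc(cc(OC)c1O[Si](C(C)C)(C(C)C)C(C)C)CO[C@@H](c1cc(OC)c(O[Si](C(C)C)(C(C)C)C(C)C)c(OC)c1)[C@@H](CO[Si](C)(C)C(C)(C)C)C(C(=O)C(F)(F)F)C(=O)OC(C)(C)C | intermediate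
12 | tert-butyl (3R,4R)-2-diazo-3-{[tert-butyl(dimethyl)silyl]oxymethyl}-4-Ar-4-(Ar-methoxy)butanoate | COc1cc(cc(OC)c1O[Si](C(C)C)(C(C)C)C(C)C)CO[C@@H](c1cc(OC)c(O[Si](C(C)C)(C(C)C)C(C)C)c(OC)c1)[C@@H](CO[Si](C)(C)C(C)(C)C)C(=[N+]=[N-])C(=O)OC(C)(C)C | intermediate
13 | tert-butyl (2S,4R,5R)-4-{[tert-butyl(dimethyl)silyl]oxymethyl}-2,5-di-Ar-oxolane-3-carboxylate, C3 epimers | COc1cc(cc(OC)c1O[Si](C(C)C)(C(C)C)C(C)C)[C@H]2O[C@@H](c3cc(OC)c(O[Si](C(C)C)(C(C)C)C(C)C)c(OC)c3)[C@@H](CO[Si](C)(C)C(C)(C)C)C2C(=O)OC(C)(C)C | intermediate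
14 | tert-butyl (2S,3S,4R,5R)-4-{[tert-butyl(dimethyl)silyl]oxymethyl}-2,5-di-Ar-oxolane-3-carboxylate | COc1cc(cc(OC)c1O[Si](C(C)C)(C(C)C)C(C)C)[C@H]2O[C@@H](c3cc(OC)c(O[Si](C(C)C)(C(C)C)C(C)C)c(OC)c3)[C@@H](CO[Si](C)(C)C(C)(C)C)[C@@H]2C(=O)OC(C)(C)C | intermediate
15 | [(2S,3R,4R,5R)-4-{[tert-butyl(dimethyl)silyl]oxymethyl}-2,5-di-Ar-oxolan-3-yl]methanol | COc1cc(cc(OC)c1O[Si](C(C)C)(C(C)C)C(C)C)[C@H]2O[C@@H](c3cc(OC)c(O[Si](C(C)C)(C(C)C)C(C)C)c(OC)c3)[C@@H](CO[Si](C)(C)C(C)(C)C)[C@@H]2CO | intermediate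
16 | [(2S,3R,4R,5R)-2,5-bis(4-hydroxy-3,5-dimethoxyphenyl)oxolane-3,4-diyl]dimethanol | COc1cc([C@H]2O[C@@H](c3cc(OC)c(O)c(OC)c3)[C@@H](CO)[C@@H]2CO)cc(OC)c1O | target

Total steps: 10. Longest linear sequence: 9 steps (steps 1 and 3–10 from syringaldehyde; equally steps 2–10 from the oxazolidinone).

**Steps most likely to fail**

1. Step 8. The carbenoid may collapse by 1,2-hydride migration from C4, attack the electron-rich C5 arene, or insert from the other face so that the C2 aryl group ends up trans to the C5 aryl group. The fallback closes the ring through O1–C2 and sets C2 by hydrogenation; it sets out from 7 and comes back at 13. LiBH4 in THF at 0 °C without alcohol additive, so that the Me3Si ether stays, removes the auxiliary from 7 and gives tert-butyl (3R,4R)-4-Ar-3-(hydroxymethyl)-4-(trimethylsilyloxy)butanoate F1. TBSCl and imidazole give tert-butyl (3R,4R)-3-{[tert-butyl(dimethyl)silyl]oxymethyl}-4-Ar-4-(trimethylsilyloxy)butanoate F2. Its lithium enolate (LiN(SiMe3)2, THF, −78 °C) adds to aldehyde 2 to give tert-butyl (3R,4R)-2-[Ar(hydroxy)methyl]-3-{[tert-butyl(dimethyl)silyl]oxymethyl}-4-Ar-4-(trimethylsilyloxy)butanoate F3 as a mixture at the two new centres. Dess–Martin periodinane oxidises this to the keto ester tert-butyl (3R,4R)-2-(Ar-carbonyl)-3-{[tert-butyl(dimethyl)silyl]oxymethyl}-4-Ar-4-(trimethylsilyloxy)butanoate F4. Pyridinium p-toluenesulfonate in MeOH removes the Me3Si group, and the freed C5 hydroxyl condenses with the aryl ketone to tert-butyl (4R,5R)-4-{[tert-butyl(dimethyl)silyl]oxymethyl}-2,5-di-Ar-4,5-dihydrofuran-3-carboxylate F5. Hydrogenation (H2, Rh/Al2O3, EtOAc) should add to the face away from the C4 and C5 substituents and give the all-cis ester, which is the 3R epimer of 13; the KOtBu treatment of step 8 turns it into 14.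

2. Step 4. The silyl triflate may ionise the benzylic C–O bond with hydride capture (deoxygenation, loss of C5), or the aldehyde may be reduced and etherified with itself while the hindered silyl ether stays unchanged. The fallback alkylates the free alcohol with a benzylic trichloroacetimidate in the absence of hydride; it sets out from 7 and 2 and comes back at 8. Citric acid in MeOH frees tert-butyl (3S,4R)-3-[(4R)-4-benzyl-2-oxo-1,3-oxazolidine-3-carbonyl]-4-Ar-4-hydroxybutanoate F6 from 7. NaBH4 in MeOH reduces 2 to [3,5-dimethoxy-4-(triisopropylsilyloxy)phenyl]methanol F7, and Cl3CCN with catalytic DBU gives [3,5-dimethoxy-4-(triisopropylsilyloxy)phenyl]methyl 2,2,2-trichloroacetimidate F8. F6 and F8 with catalytic TfOH in CH2Cl2 at 0 °C should give 8 by acid-catalysed imidate O-alkylation.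

3. Step 3. The ester-bearing acyl chain may compete for magnesium, so that conversion is low or facial selectivity poor, or the addition may take the opposite facial sense. The fallback is a Lewis-acid-promoted boron aldol through an open transition state with the same auxiliary; it sets out from 3 and 2 and comes back at 7. Acid 3 is joined to commercial (4R)-4-benzyl-1,3-oxazolidin-2-one under the conditions of step 2 (through anhydride 5) to give tert-butyl 4-[(4R)-4-benzyl-2-oxo-1,3-oxazolidin-3-yl]-4-oxobutanoate F9 (= 6). Its Z dibutylboron enolate (Bu2BOTf, i-Pr2NEt, CH2Cl2, 0 °C) is added at −78 °C to aldehyde 2 precomplexed with Et2AlCl. The open transition state turns the usual syn preference into anti while the enolate keeps its chelate-controlled facial bias, so the product should be tert-butyl (3S,4R)-3-[(4R)-4-benzyl-2-oxo-1,3-oxazolidine-3-carbonyl]-4-Ar-4-hydroxybutanoate F10 (= F6). Me3SiCl and imidazole give tert-butyl (3S,4R)-3-[(4R)-4-benzyl-2-oxo-1,3-oxazolidine-3-carbonyl]-4-Ar-4-(trimethylsilyloxy)butanoate F11 (= 7). Reductive etherification as in step 4 gives tert-butyl (3S,4R)-3-[(4R)-4-benzyl-2-oxo-1,3-oxazolidine-3-carbonyl]-4-Ar-4-(Ar-methoxy)butanoate F12 (= 8), and LiBH4 cleavage as in step 5 gives 9.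

**Further compounds**
F1 | step 8 | tert-butyl (3R,4R)-4-Ar-3-(hydroxymethyl)-4-(trimethylsilyloxy)butanoate | C[Si](C)(C)O[C@@H](c1cc(OC)c(O[Si](C(C)C)(C(C)C)C(C)C)c(OC)c1)[C@@H](CO)CC(=O)OC(C)(C)C
F2 | step 8 | tert-butyl (3R,4R)-3-{[tert-butyl(dimethyl)silyl]oxymethyl}-4-Ar-4-(trimethylsilyloxy)butanoate | C[Si](C)(C)O[C@@H](c1cc(OC)c(O[Si](C(C)C)(C(C)C)C(C)C)c(OC)c1)[C@@H](CO[Si](C)(C)C(C)(C)C)CC(=O)OC(C)(C)C
F3 | step 8 | tert-butyl (3R,4R)-2-[Ar(hydroxy)methyl]-3-{[tert-butyl(dimethyl)silyl]oxymethyl}-4-Ar-4-(trimethylsilyloxy)butanoate, epimers at C2 and the new carbinol | C[Si](C)(C)O[C@@H](c1cc(OC)c(O[Si](C(C)C)(C(C)C)C(C)C)c(OC)c1)[C@@H](CO[Si](C)(C)C(C)(C)C)C(C(O)c1cc(OC)c(O[Si](C(C)C)(C(C)C)C(C)C)c(OC)c1)C(=O)OC(C)(C)C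
F4 | step 8 | tert-butyl (3R,4R)-2-(Ar-carbonyl)-3-{[tert-butyl(dimethyl)silyl]oxymethyl}-4-Ar-4-(trimethylsilyloxy)butanoate, C2 epimers | C[Si](C)(C)O[C@@H](c1cc(OC)c(O[Si](C(C)C)(C(C)C)C(C)C)c(OC)c1)[C@@H](CO[Si](C)(C)C(C)(C)C)C(C(=O)c1cc(OC)c(O[Si](C(C)C)(C(C)C)C(C)C)c(OC)c1)C(=O)OC(C)(C)C
F5 | step 8 | tert-butyl (4R,5R)-4-{[tert-butyl(dimethyl)silyl]oxymethyl}-2,5-di-Ar-4,5-dihydrofuran-3-carboxylate | CC(C)(C)OC(=O)C1=C(c2cc(OC)c(O[Si](C(C)C)(C(C)C)C(C)C)c(OC)c2)O[C@@H](c2cc(OC)c(O[Si](C(C)C)(C(C)C)C(C)C)c(OC)c2)[C@H]1CO[Si](C)(C)C(C)(C)C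
F6 | step 4 | tert-butyl (3S,4R)-3-[(4R)-4-benzyl-2-oxo-1,3-oxazolidine-3-carbonyl]-4-Ar-4-hydroxybutanoate | O[C@@H](c1cc(OC)c(O[Si](C(C)C)(C(C)C)C(C)C)c(OC)c1)[C@@H](C(=O)N1[C@H](Cc2ccccc2)COC1=O)CC(=O)OC(C)(C)C
F7 | step 4 | [3,5-dimethoxy-4-(triisopropylsilyloxy)phenyl]methanol | COc1cc(CO)cc(OC)c1O[Si](C(C)C)(C(C)C)C(C)C
F8 | step 4 | [3,5-dimethoxy-4-(triisopropylsilyloxy)phenyl]methyl 2,2,2-trichloroacetimidate | COc1cc(COC(=N)C(Cl)(Cl)Cl)cc(OC)c1O[Si](C(C)C)(C(C)C)C(C)C
F9 | step 3 | tert-butyl 4-[(4R)-4-benzyl-2-oxo-1,3-oxazolidin-3-yl]-4-oxobutanoate | CC(C)(C)OC(=O)CCC(=O)N1[C@H](Cc2ccccc2)COC1=O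
F10 | step 3 | tert-butyl (3S,4R)-3-[(4R)-4-benzyl-2-oxo-1,3-oxazolidine-3-carbonyl]-4-Ar-4-hydroxybutanoate | O[C@@H](c1cc(OC)c(O[Si](C(C)C)(C(C)C)C(C)C)c(OC)c1)[C@@H](C(=O)N1[C@H](Cc2ccccc2)COC1=O)CC(=O)OC(C)(C)C
F11 | step 3 | tert-butyl (3S,4R)-3-[(4R)-4-benzyl-2-oxo-1,3-oxazolidine-3-carbonyl]-4-Ar-4-(trimethylsilyloxy)butanoate | C[Si](C)(C)O[C@@H](c1cc(OC)c(O[Si](C(C)C)(C(C)C)C(C)C)c(OC)c1)[C@@H](C(=O)N1[C@H](Cc2ccccc2)COC1=O)CC(=O)OC(C)(C)C
F12 | step 3 | tert-butyl (3S,4R)-3-[(4R)-4-benzyl-2-oxo-1,3-oxazolidine-3-carbonyl]-4-Ar-4-(Ar-methoxy)butanoate | COc1cc(cc(OC)c1O[Si](C(C)C)(C(C)C)C(C)C)CO[C@@H](c1cc(OC)c(O[Si](C(C)C)(C(C)C)C(C)C)c(OC)c1)[C@@H](C(=O)N1[C@H](Cc2ccccc2)COC1=O)CC(=O)OC(C)(C)C
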